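## The problem

Prostanoid numbering is used throughout. Ring A is C8–C9–C10–C11–C12, with the ketone at C9, chlorine on C10, C11–H, and the quaternary acetoxy carbon C12. C8 carries the (5E,7E)-dienylidene chain C7→C1 (methyl ester). C12 carries the (14Z)-oct-2-enyl chain C13→C20.

1. Ring A is a cross-conjugated, halogenated cyclopentenone: C10–Cl, C10=C11, C9=O and C8=C7 must all be arranged around one sp3 carbon.
2. C12 is the only stereocentre. It is quaternary, oxygenated and flanked by two sp2 carbons, so no other centre can control it and it cannot be corrected later. It must be (R).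
3. Three alkenes of fixed geometry (5E, 7E, 14Z) sit in two chains that must be attached at C8 and C12 without scrambling.
4. The C12 acetate is β to the C9 ketone through C8, so any C8 enolate formed while it is in place would expel it (E1cB, towards a cyclopentadienone).
5. The finished trienone is a multiple Michael acceptor and is light-sensitive at C5=C6 and C7=C8. The C13 methylene is doubly activated once C12 carries unsaturation or a carbonyl.
6. The enabling feature is C10. It is the only ring atom that makes C8 and C11 different. With C10 formally removed, ring A contracts to a cyclobutanone (C9 carbonyl, C12 at the 3-position) in which C12 lies on a mirror plane and C8 and C11 are enantiotopic methylenes.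
7. Re-inserting C10 as dichlorocarbene into an enol ether of one of these methylenes returns exactly the C9(=O)–C10(Cl)=C11 unit. The choice of methylene alone therefore fixes C12 and, at the same time, decides which carbon is left as the C8 methylene for the α-chain.

## Retrosynthesis

**20 ⇒ 19 ⇒ 18 (C12–O acyl and silyl exchange; no skeletal bond cut).** The acetate goes on last, because only when C8 is sp2 is there no α-hydrogen from which a β-acetoxy group at C12 could be eliminated. Before that point the oxygen is carried as a triethylsilyl ether (18), a poor leaving group that survives enolate chemistry. The forward steps must be a mild desilylation and a tertiary-alcohol acetylation on the trienone.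

**18 ⇒ 11 + 14 (C7=C8 cut; aldol condensation).** C8 of chloroenone 11 is the only enolisable carbon, since C12 is quaternary, so regiochemistry is not in question. Cutting C5=C6 or C6–C7 instead would need a ring-bound dienal or a phosphonate, both harder to make. Aldehyde 14 carries C1–C7 with the 5E alkene already set and comes in one step from 12 and 13 by cross-metathesis (C5=C6 cut). The forward reaction must give the 7E geometry on dehydration.

**11 ⇒ 10 (C14=C15 as an alkyne).** The Z alkene is carried as a triple bond through the carbene step, because an internal alkyne is a far poorer partner for an electrophilic carbene than a cis-alkene. It is semi-hydrogenated before the diene is installed. The forward step must leave the chloroenone untouched.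

**10 ⇒ 8 (C9–C10 and C10–C11 cut; C10 with its chlorine excised as :CCl2).** This is the key disconnection. Instead of building a cyclopentenone and then oxidising and chlorinating it, the chlorine-bearing carbon is taken out, leaving the silyl enol ether 8 of a cyclobutanone. The precursor has one ring carbon fewer, no chlorine and no enone. The forward reaction is cyclopropanation of the strained enol ether to a housane (9) and strain-driven opening to the 2-chloroenone. It must deliver C10 between C9 and C11 only, which the position of the enol double bond guarantees.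

**8 ⇒ 6 (enol C=C; desymmetrisation).** Ketone 6 is achiral: C12 lies on its mirror plane. A chiral lithium amide must choose one of the two enantiotopic methylenes. The enolised carbon becomes C11 and the other becomes C8. This replaces an enantioselective C–C or C–O bond formation at a fully substituted carbon by a choice between two CH2 groups, and no bond to C12 is made or broken after this point.

**6 ⇒ 5 ⇒ 4 ⇒ 1 + 2 (C12–C13 cut; carbonyl addition).** Ketone 6 is the hydrolysed form of the ethyl enol ether 5. Compound 5 is the silylated adduct 4 of an oct-2-ynyl zinc reagent (from bromide 2) with commercial 3-ethoxycyclobut-2-en-1-one 1. The four-membered ring and all its oxygen functions are bought; only one C–C bond has to be made, without stereocontrol, because the stereochemical information is deliberately erased in 6 and written in at step 4.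

## Roads not taken

**Alternative 1:** (the obvious route) Cut C7=C8 by aldol and C12–C13 by carbonyl addition on a preformed five-membered ring. An oct-2-ynyl metal is added to a mono-protected cyclopent-4-ene-1,3-dione to give racemic 4-hydroxy-4-(oct-2-yn-1-yl)cyclopent-2-en-1-one A1. This is resolved, chlorinated at C10 by nucleophilic epoxidation and HCl opening, protected, and condensed with 14. The forward key step is an unselective carbonyl addition, so half of the material is lost in the resolution. Chlorine and the C10=C11 unsaturation need a separate oxidation/halogenation sequence on a compound that already carries the sensitive tertiary carbinol. The chosen plan obtains C12 by induction and gets C10, its chlorine and the enone from one carbon atom in one operation.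

**Alternative 2:** Dearomatisation of a furan. 2-Methyl-5-(oct-2-yn-1-yl)furan A2 is opened oxidatively to the cis-enedione (3Z)-tridec-3-en-7-yne-2,5-dione A3. Intramolecular aldol of the methyl ketone onto the C12 carbonyl (C8–C12 bond) again gives A1. The flat furan supplies all five ring carbons cheaply, but the aldol is racemic. The most acidic position of A3 is the C13 methylene between ketone and alkyne, which leads to the wrong ring or to an allene. Chlorine is still missing. In the chosen plan the only enolisation is at two methylenes that differ solely in being enantiotopic.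

**Alternative 3:** Cut C12–C13 last. The ω-chain would be added by catalytic asymmetric propargylation to the fully elaborated ene-dione methyl (5E,7E)-7-(3-chloro-2,5-dioxocyclopent-3-en-1-ylidene)hept-5-enoate A4. This is maximally convergent, but A4 is planar and triply electrophilic (two carbonyls, 1,4- and 1,6-acceptor positions). The catalyst would have to select C12 over C9 and one face with nothing but a distant chlorine to guide it. The chosen plan makes the stereo-determining event a proton removal on a compact ketone with a single functional group.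

Key step: step 5

**Assumption:** lithium (R,R)-bis(1-phenylethyl)amide is taken to enolise the methylene that leads to (S)-8. The sense of induction on this substrate is assigned by analogy. If it proves opposite, the (S,S)-amide is used with no other change. Compounds 1, 2, 12 and 13 are purchased.

## Steps

Step 1
Reactants: 1 3-ethoxycyclobut-2-en-1-one; 2 1-bromooct-2-yne
Product: 4 3-ethoxy-1-(oct-2-yn-1-yl)cyclobut-2-en-1-ol (racemic), via octa-1,2-dien-3-ylzinc bromide 3 (not isolated)
Conditions: Zn dust (activated), THF, 0 °C → rt; cold aq. NaHCO3 work-up, no acidic silica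
Reagents that add atoms: none
Why: Barbier-type propargylation: zinc inserts into 2 to give allenylzinc 3, which adds to the strained ketone carbonyl of 1 through a cyclic SE2' transition state, so the C12–C13 bond forms at the CH2 terminus and the triple bond is regenerated in the oct-2-ynyl position; 1,2-addition is expected because the ethoxy group deactivates the β-carbon.

Step 2
Reactants: 4 3-ethoxy-1-(oct-2-yn-1-yl)cyclobut-2-en-1-ol
Product: 5 {[3-ethoxy-1-(oct-2-yn-1-yl)cyclobut-2-en-1-yl]oxy}triethylsilane (racemic)
Conditions: TESOTf, 2,6-lutidine, CH2Cl2, −78 °C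
Reagents that add atoms: triethylsilyl trifluoromethanesulfonate, CC[Si](CC)(CC)OS(=O)(=O)C(F)(F)F
Why: Silylation of a tertiary alcohol with a silyl triflate and a hindered pyridine base at low temperature; the non-acidic conditions avoid ionisation of the allylic carbinol, and the siloxy group is a poor leaving group in the enolate steps that follow.

Step 3
Reactants: 5 {[3-ethoxy-1-(oct-2-yn-1-yl)cyclobut-2-en-1-yl]oxy}triethylsilane
Product: 6 3-(oct-2-yn-1-yl)-3-[(triethylsilyl)oxy]cyclobutan-1-one (achiral)
Conditions: oxalic acid (cat.), THF/H2O, 0 °C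
Reagents that add atoms: water, O
Why: Acid-catalysed enol ether hydrolysis: rate-limiting C-protonation gives an ethoxy oxocarbenium ion that is hydrolysed to the ketone; with the tertiary oxygen capped as a silyl ether the competing dehydrative transposition to a cyclobutenone is slowed, and the product is achiral because C12 now lies on a mirror plane.

Step 4
Reactants: 6 3-(oct-2-yn-1-yl)-3-[(triethylsilyl)oxy]cyclobutan-1-one
Product: 8 (3S)-3-(oct-2-yn-1-yl)-3-[(triethylsilyl)oxy]-1-[(trimethylsilyl)oxy]cyclobut-1-ene, via lithium enolate 7 (not isolated)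
Conditions: (R,R)-bis(1-phenylethyl)amine, n-BuLi, THF; TMSCl present in situ, −100 °C; pentane, filtration, used cold without chromatography
Reagents that add atoms: chlorotrimethylsilane, C[Si](C)(C)Cl
Why: Enantiotopic-group-selective deprotonation of a prochiral cyclobutanone by a C2-symmetric chiral lithium amide with in situ silylation, a known desymmetrisation of 3-substituted cyclobutanones; the C12 stereocentre arises solely from which methylene is enolised (the enolised carbon becomes C11, the other C8), and the in situ TMSCl traps enolate 7 before it can expel the β-siloxide.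

Step 5
Reactants: 8 (3S)-3-(oct-2-yn-1-yl)-3-[(triethylsilyl)oxy]-1-[(trimethylsilyl)oxy]cyclobut-1-ene
Product: 10 (4S)-2-chloro-4-(oct-2-yn-1-yl)-4-[(triethylsilyl)oxy]cyclopent-2-en-1-one, via dichlorohousane 9 (not isolated)
Conditions: Cl3CCO2Et (slight excess over base), NaOMe, pentane, −10 → 0 °C; filtration; then 23 °C; aq. NaHCO3
Reagents that add atoms: ethyl trichloroacetate, CCOC(=O)C(Cl)(Cl)Cl
Why: Proposed new method: the closest known reaction type is the dihalocarbene one-carbon ring enlargement of five- to seven-membered cyclic silyl enol ethers to 2-halocycloalk-2-enones, extended here to a 1-siloxycyclobutene. Electrophilic singlet :CCl2 should add in a concerted [2+1] fashion to the electron-rich, strained enol ether double bond of 8, far faster than to the alkyne, closing the cyclopropane of housane 9 on either face. Ionisation of the endo chloride, assisted by the siloxy oxygen and concerted with disrotatory opening of the central C1–C4 bond (cyclopropyl-to-allyl cation), releases the strain of the bicyclo[2.1.0]pentane and gives a 2-chloro-1-siloxycyclopentenyl cation, from which chloride removes the silyl group to leave 10. The five-membered ring therefore arises by enlargement of the four-membered ring through electrocyclic opening of the fused cyclopropane, not by an end-to-end closure. No new stereocentre survives: C12 is a spectator fixed in step 4, and both diastereomers of 9 converge on one product. The selectivity needed is positional, the carbene carbon entering between C9 and C11 only; this is secured because only the enolised methylene carries the double bond, so C8 stays a CH2 for step 8.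

Step 6
Reactants: 10 (4S)-2-chloro-4-(oct-2-yn-1-yl)-4-[(triethylsilyl)oxy]cyclopent-2-en-1-one
Product: 11 (4S)-2-chloro-4-[(2Z)-oct-2-en-1-yl]-4-[(triethylsilyl)oxy]cyclopent-2-en-1-one
Conditions: H2 (1 atm), Lindlar catalyst (Pd/CaCO3 poisoned with Pb(OAc)2), quinoline, EtOAc, 0 °C, stopped after one equivalent of H2
Reagents that add atoms: none
Why: Lindlar semi-hydrogenation delivers H2 syn to the alkyne to give the (14Z)-alkene; the poisoned catalyst and quinoline should leave the hindered, electron-poor trisubstituted chloroenone and its C–Cl bond alone.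

Step 7
Reactants: 12 methyl hex-5-enoate; 13 (2E)-but-2-enal
Product: 14 methyl (5E)-7-oxohept-5-enoate
Conditions: second-generation Hoveyda–Grubbs catalyst RuCl2(=CH-C6H4-2-OiPr)(1,3-dimesitylimidazolidin-2-ylidene) (cat.), excess 13, CH2Cl2, 40 °C
Reagents that add atoms: none
Why: Cross-metathesis of a terminal alkene with an α,β-unsaturated aldehyde; the conjugated product forms under thermodynamic control as the (E)-enal, and propene is lost.

Step 8
Reactants: 11 (4S)-2-chloro-4-[(2Z)-oct-2-en-1-yl]-4-[(triethylsilyl)oxy]cyclopent-2-en-1-one; 14 methyl (5E)-7-oxohept-5-enoate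
Product: 16 methyl (5E)-7-{(2S)-4-chloro-2-[(2Z)-oct-2-en-1-yl]-5-oxo-2-[(triethylsilyl)oxy]cyclopent-3-en-1-yl}-7-hydroxyhept-5-enoate (diastereomer mixture at C7 and C8), via lithium dienolate 15 (not isolated)
Conditions: LDA, THF, −78 °C; then 14, −78 °C; AcOH quench
Reagents that add atoms: none
Why: Kinetic lithium enolate aldol addition: C8 is the only enolisable position of 11, so LDA gives the cross-conjugated dienolate 15, which adds 1,2 to the enal at −78 °C; the new centres at C7 and C8 are removed in step 9 and need no control, and the C12 siloxide is too poor a leaving group to be lost at this temperature.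

Step 9
Reactants: 16 methyl (5E)-7-{(2S)-4-chloro-2-[(2Z)-oct-2-en-1-yl]-5-oxo-2-[(triethylsilyl)oxy]cyclopent-3-en-1-yl}-7-hydroxyhept-5-enoate
Product: 18 methyl (5E,7E)-7-{(2R)-4-chloro-2-[(2Z)-oct-2-en-1-yl]-5-oxo-2-[(triethylsilyl)oxy]cyclopent-3-en-1-ylidene}hept-5-enoate, via allylic mesylate 17 (not isolated)
Conditions: MsCl, Et3N, CH2Cl2, 0 °C; then DBU, 0 °C → rt, in the dark
Reagents that add atoms: none
Why: Mesylation followed by E1cB elimination through the C8 enolate; the C7 mesylate is expelled in preference to the C12 siloxide, both aldol diastereomers converge, and the (7E) geometry (C6 anti to the C9 carbonyl) should predominate while the 5E alkene of 14 is untouched.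

Step 10
Reactants: 18 methyl (5E,7E)-7-{(2R)-4-chloro-2-[(2Z)-oct-2-en-1-yl]-5-oxo-2-[(triethylsilyl)oxy]cyclopent-3-en-1-ylidene}hept-5-enoate
Product: 19 methyl (5E,7E)-7-{(2R)-4-chloro-2-hydroxy-2-[(2Z)-oct-2-en-1-yl]-5-oxocyclopent-3-en-1-ylidene}hept-5-enoate
Conditions: HF·pyridine, pyridine, THF, 0 °C → rt, in the dark
Reagents that add atoms: none
Why: Fluoride-mediated cleavage of a tertiary triethylsilyl ether under buffered, weakly acidic conditions that the trienone, the ester and the alkenes tolerate; no C8 enolate can form any longer, so the free tertiary alcohol is stable.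

Step 11
Reactants: 19 methyl (5E,7E)-7-{(2R)-4-chloro-2-hydroxy-2-[(2Z)-oct-2-en-1-yl]-5-oxocyclopent-3-en-1-ylidene}hept-5-enoate
Product: 20 methyl (5E,7E)-7-{(2R)-2-acetoxy-4-chloro-2-[(2Z)-oct-2-en-1-yl]-5-oxocyclopent-3-en-1-ylidene}hept-5-enoate (target)
Conditions: Ac2O, DMAP, Et3N, CH2Cl2, rt, in the dark
Reagents that add atoms: acetic anhydride, CC(=O)OC(C)=O
Why: DMAP-catalysed acylation of a hindered tertiary alcohol with acetic anhydride; with C8 now sp2 there is no α-hydrogen from which the new β-acetoxy group could be eliminated, which is why acetylation is left to the end.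

## Compound list

1 | 3-ethoxycyclobut-2-en-1-one | CCOC1=CC(=O)C1 | starting material
2 | 1-bromooct-2-yne | CCCCCC#CCBr | starting material
3 | octa-1,2-dien-3-ylzinc bromide | C=C=C(CCCCC)[Zn]Br | intermediate (not isolated)
4 | 3-ethoxy-1-(oct-2-yn-1-yl)cyclobut-2-en-1-ol (racemic) | CCCCCC#CCC1(O)C=C(OCC)C1 | intermediate
5 | {[3-ethoxy-1-(oct-2-yn-1-yl)cyclobut-2-en-1-yl]oxy}triethylsilane (racemic) | CCCCCC#CCC1(O[Si](CC)(CC)CC)C=C(OCC)C1 | intermediate
6 | 3-(oct-2-yn-1-yl)-3-[(triethylsilyl)oxy]cyclobutan-1-one | CCCCCC#CCC1(O[Si](CC)(CC)CC)CC(=O)C1 | intermediate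
7 | lithium (3S)-3-(oct-2-yn-1-yl)-3-[(triethylsilyl)oxy]cyclobut-1-en-1-olate | CCCCCC#CC[C@@]1(O[Si](CC)(CC)CC)C=C(O[Li])C1 | intermediate (not isolated)
8 | (3S)-3-(oct-2-yn-1-yl)-3-[(triethylsilyl)oxy]-1-[(trimethylsilyl)oxy]cyclobut-1-ene | CCCCCC#CC[C@@]1(O[Si](CC)(CC)CC)C=C(O[Si](C)(C)C)C1 | intermediate
9 | (3S)-5,5-dichloro-3-(oct-2-yn-1-yl)-3-[(triethylsilyl)oxy]-1-[(trimethylsilyl)oxy]bicyclo[2.1.0]pentane (both cis-fused diastereomers at C1/C4) | CCCCCC#CC[C@@]1(O[Si](CC)(CC)CC)C2C(Cl)(Cl)C2(O[Si](C)(C)C)C1 | intermediate (not isolated)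
10 | (4S)-2-chloro-4-(oct-2-yn-1-yl)-4-[(triethylsilyl)oxy]cyclopent-2-en-1-one | CCCCCC#CC[C@@]1(O[Si](CC)(CC)CC)C=C(Cl)C(=O)C1 | intermediate
11 | (4S)-2-chloro-4-[(2Z)-oct-2-en-1-yl]-4-[(triethylsilyl)oxy]cyclopent-2-en-1-one | CCCCC/C=C\C[C@@]1(O[Si](CC)(CC)CC)C=C(Cl)C(=O)C1 | intermediate
12 | methyl hex-5-enoate | C=CCCCC(=O)OC | starting material
13 | (2E)-but-2-enal | C/C=C/C=O | starting material
14 | methyl (5E)-7-oxohept-5-enoate | O=C/C=C/CCCC(=O)OC | intermediate
15 | lithium (3S)-5-chloro-3-[(2Z)-oct-2-en-1-yl]-3-[(triethylsilyl)oxy]cyclopenta-1,4-dien-1-olate | CCCCC/C=C\C[C@@]1(O[Si](CC)(CC)CC)C=C(Cl)C(O[Li])=C1 | intermediate (not isolated)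
16 | methyl (5E)-7-{(2S)-4-chloro-2-[(2Z)-oct-2-en-1-yl]-5-oxo-2-[(triethylsilyl)oxy]cyclopent-3-en-1-yl}-7-hydroxyhept-5-enoate (mixture at C7 and C8) | CCCCC/C=C\C[C@@]1(O[Si](CC)(CC)CC)C=C(Cl)C(=O)C1C(O)/C=C/CCCC(=O)OC | intermediate
17 | methyl (5E)-7-{(2S)-4-chloro-2-[(2Z)-oct-2-en-1-yl]-5-oxo-2-[(triethylsilyl)oxy]cyclopent-3-en-1-yl}-7-[(methylsulfonyl)oxy]hept-5-enoate (mixture at C7 and C8) | CCCCC/C=C\C[C@@]1(O[Si](CC)(CC)CC)C=C(Cl)C(=O)C1C(OS(C)(=O)=O)/C=C/CCCC(=O)OC | intermediate (not isolated)
18 | methyl (5E,7E)-7-{(2R)-4-chloro-2-[(2Z)-oct-2-en-1-yl]-5-oxo-2-[(triethylsilyl)oxy]cyclopent-3-en-1-ylidene}hept-5-enoate | CCCCC/C=C\C[C@@]1(O[Si](CC)(CC)CC)C=C(Cl)C(=O)/C1=C/C=C/CCCC(=O)OC | intermediate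
19 | methyl (5E,7E)-7-{(2R)-4-chloro-2-hydroxy-2-[(2Z)-oct-2-en-1-yl]-5-oxocyclopent-3-en-1-ylidene}hept-5-enoate | CCCCC/C=C\C[C@@]1(O)C=C(Cl)C(=O)/C1=C/C=C/CCCC(=O)OC | intermediate
20 | methyl (5E,7E)-7-{(2R)-2-acetoxy-4-chloro-2-[(2Z)-oct-2-en-1-yl]-5-oxocyclopent-3-en-1-ylidene}hept-5-enoate | CCCCC/C=C\C[C@@]1(OC(C)=O)C=C(Cl)C(=O)/C1=C/C=C/CCCC(=O)OC | target

## Step count and least certain steps

Total step count: 11. Longest linear sequence: 10 (steps 1–6 and 8–11); step 7 is a one-step side branch.

**Step 5 (key step, proposed new method).**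
- What may go wrong: the siloxycyclobutene may be consumed before it is cyclopropanated, or the housane may open unselectively. The four-membered enol ether is more strained and more labile than its five- to seven-membered counterparts. It can undergo thermal conrotatory ring opening to a bis(siloxy)diene, which the C12 siloxy donor accelerates. Methoxide can desilylate it. Homolysis of the central bond of 9 could compete with the ionisation that leads to 10.
- Fallback (known reaction types only; sets out from 2, returns at 10): Barbier addition of 2 (Zn, THF) to cyclopent-3-en-1-one gives 1-(oct-2-yn-1-yl)cyclopent-3-en-1-ol F1. Hydroxyl-directed epoxidation (VO(acac)2, t-BuOOH) gives the meso cis-epoxy alcohol 3-(oct-2-yn-1-yl)-6-oxabicyclo[3.1.0]hexan-3-ol F2. Silylation (TESOTf, 2,6-lutidine) gives its triethylsilyl ether F3. Enantioselective β-elimination of the meso epoxide with a chiral lithium amide (lithium (R)-2-(pyrrolidin-1-ylmethyl)pyrrolidide or its enantiomer, as required) gives (1R,4S)-4-(oct-2-yn-1-yl)-4-[(triethylsilyl)oxy]cyclopent-2-en-1-ol F4. Oxidation (Dess–Martin periodinane) gives (4S)-4-(oct-2-yn-1-yl)-4-[(triethylsilyl)oxy]cyclopent-2-en-1-one F5. Nucleophilic epoxidation (H2O2, NaOH, MeOH) gives (4S)-4-(oct-2-yn-1-yl)-4-[(triethylsilyl)oxy]-6-oxabicyclo[3.1.0]hexan-2-one F6. Opening at C10 with HCl and loss of water then gives 10. Here the base distinguishes the two epoxide carbons, and the directed cis-epoxidation ties that choice to C12.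

**Step 4.**
- What may go wrong: poor discrimination between the two enantiotopic methylenes. Both C3 substituents are non-hydrogen groups, so the conformational bias of the ring that the chiral amide reads is small. A second risk is β-elimination of the siloxide from enolate 7 if silylation lags.
- Fallback (sets out from 6, returns at 10): resolution in place of induction. Achiral base (LDA, TMSCl in situ) gives racemic 3-(oct-2-yn-1-yl)-3-[(triethylsilyl)oxy]-1-[(trimethylsilyl)oxy]cyclobut-1-ene F7. Ring enlargement under the conditions of step 5 gives racemic 2-chloro-4-(oct-2-yn-1-yl)-4-[(triethylsilyl)oxy]cyclopent-2-en-1-one F8. Preparative chromatography on a chiral stationary phase (cellulose or amylose carbamate) separates the enantiomers to give 10.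

**Step 3.**
- What may go wrong: acid-promoted loss of the tertiary allylic siloxy group, by ionisation assisted by the enol ether and leading to a 3-substituted cyclobutenone, may compete with C-protonation of the enol ether.
- Fallback (sets out from 2, returns at 6; no enol ether involved): Barbier addition of 2 (Zn) to 1,3-dichloropropan-2-one gives 1-chloro-2-(chloromethyl)dec-4-yn-2-ol F9. With 2-lithio-1,3-dithiane and then n-BuLi, two successive epoxide closures and openings stitch the four-membered ring to give 2-(oct-2-yn-1-yl)-5,9-dithiaspiro[3.5]nonan-2-ol F10. Silylation (TESOTf, 2,6-lutidine) gives triethyl{[2-(oct-2-yn-1-yl)-5,9-dithiaspiro[3.5]nonan-2-yl]oxy}silane F11. Dithioketal cleavage (MeI, CaCO3, aq. MeCN) gives 6.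

**Step 6.**
- What may go wrong: over-reduction. Hydrogenolysis of the C10–Cl bond or saturation of the chloroenone may compete with semi-hydrogenation, since all three take place on the same palladium surface.
- Fallback (sets out from 6, returns at 11): reduce before the ring is elaborated. Lindlar semi-hydrogenation of 6, which has no other reducible group, gives 3-[(2Z)-oct-2-en-1-yl]-3-[(triethylsilyl)oxy]cyclobutan-1-one F12. Desymmetrisation as in step 4 gives (3S)-3-[(2Z)-oct-2-en-1-yl]-3-[(triethylsilyl)oxy]-1-[(trimethylsilyl)oxy]cyclobut-1-ene F13. Ring enlargement as in step 5 gives 11. This relies on the much higher nucleophilicity of the siloxycyclobutene than of a cis-dialkyl alkene towards :CCl2.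

**Step 9.**
- What may go wrong: loss of geometric control in the elimination. The quaternary C12 crowds the 7E geometry, so the 7Z isomer may form, and light can scramble C5=C6 and C7=C8.
- Fallback (sets out from 16, returns at 18): thermodynamic instead of kinetic control. The mixture from the elimination is separated. The isomer methyl (5E,7Z)-7-{(2R)-4-chloro-2-[(2Z)-oct-2-en-1-yl]-5-oxo-2-[(triethylsilyl)oxy]cyclopent-3-en-1-ylidene}hept-5-enoate F14 is re-equilibrated by reversible radical addition (catalytic I2, or PhSSPh under visible light) and recycled to 18.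

## Further compounds

F1 | step 5 | 1-(oct-2-yn-1-yl)cyclopent-3-en-1-ol | CCCCCC#CCC1(O)CC=CC1
F2 | step 5 | 3-(oct-2-yn-1-yl)-6-oxabicyclo[3.1.0]hexan-3-ol (meso, hydroxyl cis to the epoxide oxygen) | CCCCCC#CC[C@@]1(O)C[C@@H]2O[C@@H]2C1
F3 | step 5 | triethyl{[3-(oct-2-yn-1-yl)-6-oxabicyclo[3.1.0]hexan-3-yl]oxy}silane (meso, siloxy cis to the epoxide oxygen) | CCCCCC#CC[C@@]1(O[Si](CC)(CC)CC)C[C@@H]2O[C@@H]2C1
F4 | step 5 | (1R,4S)-4-(oct-2-yn-1-yl)-4-[(triethylsilyl)oxy]cyclopent-2-en-1-ol | CCCCCC#CC[C@@]1(O[Si](CC)(CC)CC)C=C[C@H](O)C1
F5 | step 5 | (4S)-4-(oct-2-yn-1-yl)-4-[(triethylsilyl)oxy]cyclopent-2-en-1-one | CCCCCC#CC[C@@]1(O[Si](CC)(CC)CC)C=CC(=O)C1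
F6 | step 5 | (4S)-4-(oct-2-yn-1-yl)-4-[(triethylsilyl)oxy]-6-oxabicyclo[3.1.0]hexan-2-one (epoxide diastereomers) | CCCCCC#CC[C@@]1(O[Si](CC)(CC)CC)C2OC2C(=O)C1
F7 | step 4 | 3-(oct-2-yn-1-yl)-3-[(triethylsilyl)oxy]-1-[(trimethylsilyl)oxy]cyclobut-1-ene (racemic) | CCCCCC#CCC1(O[Si](CC)(CC)CC)C=C(O[Si](C)(C)C)C1
F8 | step 4 | 2-chloro-4-(oct-2-yn-1-yl)-4-[(triethylsilyl)oxy]cyclopent-2-en-1-one (racemic) | CCCCCC#CCC1(O[Si](CC)(CC)CC)C=C(Cl)C(=O)C1
F9 | step 3 | 1-chloro-2-(chloromethyl)dec-4-yn-2-ol | CCCCCC#CCC(O)(CCl)CCl
F10 | step 3 | 2-(oct-2-yn-1-yl)-5,9-dithiaspiro[3.5]nonan-2-ol | CCCCCC#CCC1(O)CC2(C1)SCCCS2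
F11 | step 3 | triethyl{[2-(oct-2-yn-1-yl)-5,9-dithiaspiro[3.5]nonan-2-yl]oxy}silane | CCCCCC#CCC1(O[Si](CC)(CC)CC)CC2(C1)SCCCS2
F12 | step 6 | 3-[(2Z)-oct-2-en-1-yl]-3-[(triethylsilyl)oxy]cyclobutan-1-one | CCCCC/C=C\CC1(O[Si](CC)(CC)CC)CC(=O)C1
F13 | step 6 | (3S)-3-[(2Z)-oct-2-en-1-yl]-3-[(triethylsilyl)oxy]-1-[(trimethylsilyl)oxy]cyclobut-1-ene | CCCCC/C=C\C[C@@]1(O[Si](CC)(CC)CC)C=C(O[Si](C)(C)C)C1
F14 | step 9 | methyl (5E,7Z)-7-{(2R)-4-chloro-2-[(2Z)-oct-2-en-1-yl]-5-oxo-2-[(triethylsilyl)oxy]cyclopent-3-en-1-ylidene}hept-5-enoate | CCCCC/C=C\C[C@@]1(O[Si](CC)(CC)CC)C=C(Cl)C(=O)/C1=C\C=C\CCCC(=O)OC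
A1 | alternative 1 | 4-hydroxy-4-(oct-2-yn-1-yl)cyclopent-2-en-1-one (racemic) | CCCCCC#CCC1(O)C=CC(=O)C1
A2 | alternative 2 | 2-methyl-5-(oct-2-yn-1-yl)furan | CCCCCC#CCc1ccc(C)o1
A3 | alternative 2 | (3Z)-tridec-3-en-7-yne-2,5-dione | CCCCCC#CCC(=O)/C=C\C(=O)C
A4 | alternative 3 | methyl (5E,7E)-7-(3-chloro-2,5-dioxocyclopent-3-en-1-ylidene)hept-5-enoate | COC(=O)CCC/C=C/C=C1\C(=O)C=C(Cl)C1=O
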